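The route rests on disconnecting ring C of the upper epicatechin gallate unit across C4a–C4 and C2–C3. This is a cationic (4+2) annulation (oxa-Povarov) between an O-aryl oxocarbenium ion (C4a, C8a, O1, C2) and an (E)-enol gallate (C3=C4) already attached to C8 of the middle unit. The step exploits two features: C4 is benzylic to the phloroglucinol-type ring A of the epigallocatechin unit, and C3 carries the target's own gallate. The first stabilises the C4 cation; the second bridges it and enforces 3,4-trans closure. The precursor is the perbenzylated epigallocatechin gallate-(4β→8)-catechin gallate dimer bearing an (E)-2-(galloyloxy)vinyl group, plus a phenol-derived mixed acetal.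

Key step: step 12

Remark: the target is read as epicatechin-3-O-gallate-(4β→8)-epigallocatechin-3-O-gallate-(4β→8)-catechin-3-O-gallate (upper unit 2R,3R,4R; middle unit 2R,3R,4S; lower unit 2R,3S); flavan numbering (O1, C2, C3, C4, C4a, C5–C8, C8a) is used throughout.

Remark: the antipode of the chiral squaramide in step 12 that matches the resident chirality of 13 and delivers the 2R ring C is assumed to be found by a trial with both antipodes.

**Step 1**
Reactants: 1 (+)-catechin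
Product: 2 5,7,3',4'-tetra-O-benzyl-(+)-catechin
Conditions: BnBr (4.4 equiv), K2CO3, DMF, 0 °C → rt
Reagents that add atoms: benzyl bromide, BrCc1ccccc1
Why: Williamson etherification; carbonate deprotonates only the four phenols, so the secondary C3 hydroxyl stays free and no stereocentre is touched.

**Step 2**
Reactants: 2 5,7,3',4'-tetra-O-benzyl-(+)-catechin; 3 3,4,5-tris(benzyloxy)benzoic acid
Product: 4 5,7,3',4'-tetra-O-benzyl-(+)-catechin 3-O-[3,4,5-tris(benzyloxy)benzoate]
Conditions: DCC, DMAP (10 mol %), CH2Cl2, rt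
Reagents that add atoms: none
Why: Steglich esterification acylates the C3 oxygen without breaking a bond to C3, so the 2R,3S configuration is kept.

**Step 3**
Reactants: 5 (−)-epigallocatechin
Product: 6 5,7,3',4',5'-penta-O-benzyl-(−)-epigallocatechin
Conditions: BnBr (5.5 equiv), K2CO3, DMF, 0 °C → rt, argon, dark
Reagents that add atoms: benzyl bromide, BrCc1ccccc1
Why: Williamson etherification; carbonate deprotonates only the five phenols, so the secondary C3 hydroxyl stays free, exclusion of air and light protects the base-sensitive pyrogallol ring B, and no bond to C2 or C3 is broken.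

**Step 4**
Reactants: 6 5,7,3',4',5'-penta-O-benzyl-(−)-epigallocatechin
Product: 7 4β-(2-ethoxyethoxy)-5,7,3',4',5'-penta-O-benzyl-epigallocatechin
Conditions: DDQ (2 equiv), 2-ethoxyethanol, CH2Cl2, rt
Reagents that add atoms: 2-ethoxyethanol, CCOCCO
Why: DDQ benzylic oxidation; hydride abstraction at C4 gives a cation stabilised by the 5,7-dibenzyloxy ring A, which the alcohol traps trans to the C3 hydroxyl (4β), and this centre is ionised again in step 7.

**Step 5**
Reactants: 7 4β-(2-ethoxyethoxy)-5,7,3',4',5'-penta-O-benzyl-epigallocatechin; 3 3,4,5-tris(benzyloxy)benzoic acid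
Product: 8 4β-(2-ethoxyethoxy)-octa-O-benzyl-epigallocatechin 3-O-gallate
Conditions: DCC, DMAP (20 mol %), CH2Cl2, rt
Reagents that add atoms: none
Why: Steglich esterification acylates the C3 oxygen without breaking a bond to C3, and the neutral conditions leave the acid-labile benzylic C4 ether untouched.

**Step 6**
Reactants: 8 4β-(2-ethoxyethoxy)-octa-O-benzyl-epigallocatechin 3-O-gallate
Product: 9 8-bromo-4β-(2-ethoxyethoxy)-octa-O-benzyl-epigallocatechin 3-O-gallate
Conditions: NBS (1.05 equiv), CH2Cl2, −78 → −20 °C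
Reagents that add atoms: N-bromosuccinimide, O=C1CCC(=O)N1Br
Why: Electrophilic aromatic bromination at C8, the most accessible nucleophilic position of ring A; the bromine blocks self-condensation in step 7 and later serves as the cross-coupling handle.

**Step 7**
Reactants: 9 8-bromo-4β-(2-ethoxyethoxy)-octa-O-benzyl-epigallocatechin 3-O-gallate; 4 5,7,3',4'-tetra-O-benzyl-(+)-catechin 3-O-[3,4,5-tris(benzyloxy)benzoate] (4 equiv)
Product: 10 pentadeca-O-benzyl 8-bromo-epigallocatechin-3-O-gallate-(4β→8)-catechin-3-O-gallate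
Conditions: TMSOTf (0.3 equiv), CH2Cl2, −78 → −40 °C
Reagents that add atoms: none
Why: Friedel–Crafts-type flavan-4-yl cation coupling; ionisation of the 4-alkoxy group gives a gallate-bridged C4 cation that C8 of the excess nucleophile attacks anti to the C3 gallate (4β, 3,4-trans), while the C8 bromine of the electrophile prevents oligomerisation.

**Step 8**
Reactants: 10 pentadeca-O-benzyl 8-bromo-epigallocatechin-3-O-gallate-(4β→8)-catechin-3-O-gallate; 11 (E)-1,2-bis(4,4,5,5-tetramethyl-1,3,2-dioxaborolan-2-yl)ethene (3 equiv)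
Product: 12 dimer carrying an (E)-2-(pinacolboryl)vinyl group at C8 of the epigallocatechin unit
Conditions: Pd(OAc)2 (10 mol %), SPhos (20 mol %), K3PO4, toluene/H2O, 70 °C
Reagents that add atoms: none
Why: Suzuki–Miyaura mono-coupling; the bulky electron-rich phosphine allows oxidative addition of zerovalent palladium into the di-ortho-oxygenated bromide, excess 11 and the hindered product suppress a second coupling, and the (E)-geometry is retained.

**Step 9**
Reactants: 12 dimer (E)-alkenyl pinacol boronate; 3 3,4,5-tris(benzyloxy)benzoic acid (3 equiv)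
Product: 13 dimer carrying an (E)-2-[3,4,5-tris(benzyloxy)benzoyloxy]vinyl group at C8 of the epigallocatechin unit
Conditions: Cu(OAc)2 (30 mol %), DMAP, 4 Å MS, O2 (1 atm), CH2Cl2, rt
Reagents that add atoms: none
Why: Chan–Lam-type oxidative C–O coupling of an alkenylboronate with a carboxylic acid; transmetalation and reductive elimination at copper proceed with retention, so the (E)-enol ester should result.

**Step 10**
Reactants: 14 3,4-bis(benzyloxy)benzaldehyde
Product: 15 3,4-bis(benzyloxy)benzaldehyde dimethyl acetal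
Conditions: HC(OMe)3, TsOH (cat.), MeOH, rt
Reagents that add atoms: trimethyl orthoformate, COC(OC)OC
Why: Acid-catalysed acetalisation driven to completion by the orthoformate, which delivers the methoxy groups and ends up as methyl formate.

**Step 11**
Reactants: 15 3,4-bis(benzyloxy)benzaldehyde dimethyl acetal; 16 3,5-bis(benzyloxy)phenol
Product: 18 racemic [3,5-bis(benzyloxy)phenoxy](methoxy)[3,4-bis(benzyloxy)phenyl]methane, via alpha-chlorobenzyl methyl ether 17 (not isolated)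
Conditions: AcCl, CH2Cl2, 0 °C → rt, evaporation; then 16, NaH, THF/DMF, −40 → 0 °C
Reagents that add atoms: none
Why: Acetal-to-α-chloro ether exchange followed by Williamson-type O-alkylation of the sodium phenoxide, where a hard α-alkoxy halide and a polar aprotic medium favour O- over C-alkylation; the acetal carbon is racemic and becomes planar in step 12.

**Step 12**
Reactants: 13 dimer (E)-enol gallate; 18 mixed acetal (3 equiv, slow addition)
Product: 19 docosa-O-benzyl epicatechin-3-O-gallate-(4β→8)-epigallocatechin-3-O-gallate-(4β→8)-catechin-3-O-gallate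
Conditions: TMSOTf (20 mol %), chiral arylpyrrolidine tert-leucinamide squaramide (25 mol %), 5 Å MS, toluene/CH2Cl2, −78 → −50 °C, then Et3N
Reagents that add atoms: none
Why: Proposed new method: TMSOTf removes methoxide from 18 to give the O-aryl oxocarbenium ion (a cationic 2-oxadiene spanning C4a, C8a, O1 and C2) as a chiral ion pair with the squaramide-bound triflate; the enol ester carbon that becomes C3 adds to C2, the resulting C4 cation is benzylic to ring A of the epigallocatechin unit and bridged by the gallate carbonyl as a 1,3-dioxolan-2-ylium ion, and the phenoxy ring then attacks C4 ortho to O1 with loss of a proton. The closest known reactions are the SnCl4-promoted oxa-Povarov reaction of O-aryl oxocarbenium ions with styrenes and the enantioselective additions to acetal-derived oxocarbenium triflates under squaramide and silyl triflate catalysis, while an enol ester as the two-carbon partner and asymmetric control of this annulation are new. Ring C (O1, C2, C3, C4, C4a, C8a) is closed as a formal inverse-electron-demand (4+2) annulation, its second bond by a 6-exo-tet Friedel–Crafts opening of the acyloxonium ion. C2 is set by the catalyst, which shields one face of the oxocarbenium ion; C3 is set by approach of the (E)-alkene with the gallate endo (carbonyl oxygen next to the cationic O1=C2) and the very large dimer residue exo, giving 2,3-cis; C4 is set by anti opening of the acyloxonium ion (equally by suprafacial addition to the (E)-alkene), giving 3,4-trans. The step needs regioselectivity for C3 as the nucleophilic carbon, secured by the weakly donating acyloxy group against the 2,4,6-trioxygenated aryl group, and chemoselectivity over the free C6 positions of the dimer, which are each flanked by two benzyloxy groups. The resident stereocentres are remote, so the absolute configuration of the new ring rests on the catalyst.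

**Step 13**
Reactants: 19 docosa-O-benzyl trimer
Product: 20 epicatechin-3-O-gallate-(4β→8)-epigallocatechin-3-O-gallate-(4β→8)-catechin-3-O-gallate (CNP0321910.1)
Conditions: H2 (1 atm), Pd(OH)2/C, THF/MeOH/H2O, rt
Reagents that add atoms: none
Why: Hydrogenolysis of all twenty-two benzyl ethers; the flavan C2–O1 bonds, the interflavan bonds and the gallate esters are expected to survive these conditions, and no stereocentre is affected.

**Compound list**

1 | (+)-catechin, (2R,3S) | c1c(O)cc(O)c2c1O[C@H](c1ccc(O)c(O)c1)[C@@H](O)C2 | starting material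

2 | 5,7,3',4'-tetra-O-benzyl-(+)-catechin | c1c(OCc5ccccc5)cc(OCc5ccccc5)c2c1O[C@H](c1ccc(OCc5ccccc5)c(OCc5ccccc5)c1)[C@@H](O)C2 | intermediate

3 | 3,4,5-tris(benzyloxy)benzoic acid | OC(=O)c1cc(OCc2ccccc2)c(OCc2ccccc2)c(OCc2ccccc2)c1 | starting material

4 | 5,7,3',4'-tetra-O-benzyl-(+)-catechin 3-O-[3,4,5-tris(benzyloxy)benzoate], (2R,3S) | c1c(OCc5ccccc5)cc(OCc5ccccc5)c2c1O[C@H](c1ccc(OCc5ccccc5)c(OCc5ccccc5)c1)[C@@H](OC(=O)c1cc(OCc5ccccc5)c(OCc5ccccc5)c(OCc5ccccc5)c1)C2 | intermediate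

5 | (−)-epigallocatechin, (2R,3R) | O[C@@H]1Cc2c(O)cc(O)cc2O[C@@H]1c1cc(O)c(O)c(O)c1 | starting material

6 | 5,7,3',4',5'-penta-O-benzyl-(−)-epigallocatechin | O[C@@H]1Cc2c(OCc5ccccc5)cc(OCc5ccccc5)cc2O[C@@H]1c1cc(OCc5ccccc5)c(OCc5ccccc5)c(OCc5ccccc5)c1 | intermediate

7 | 4β-(2-ethoxyethoxy)-5,7,3',4',5'-penta-O-benzyl-epigallocatechin (2α-aryl, 3α-hydroxy, 4β-alkoxy) | O[C@@H]1[C@@H](OCCOCC)c2c(OCc5ccccc5)cc(OCc5ccccc5)cc2O[C@@H]1c1cc(OCc5ccccc5)c(OCc5ccccc5)c(OCc5ccccc5)c1 | intermediate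

8 | 4β-(2-ethoxyethoxy)-octa-O-benzyl-epigallocatechin 3-O-gallate (2α-aryl, 3α-acyloxy, 4β-alkoxy) | O=C(O[C@@H]1[C@@H](OCCOCC)c2c(OCc5ccccc5)cc(OCc5ccccc5)cc2O[C@@H]1c1cc(OCc5ccccc5)c(OCc5ccccc5)c(OCc5ccccc5)c1)c1cc(OCc5ccccc5)c(OCc5ccccc5)c(OCc5ccccc5)c1 | intermediate

9 | 8-bromo-4β-(2-ethoxyethoxy)-octa-O-benzyl-epigallocatechin 3-O-gallate | O=C(O[C@@H]1[C@@H](OCCOCC)c2c(OCc5ccccc5)cc(OCc5ccccc5)c(Br)c2O[C@@H]1c1cc(OCc5ccccc5)c(OCc5ccccc5)c(OCc5ccccc5)c1)c1cc(OCc5ccccc5)c(OCc5ccccc5)c(OCc5ccccc5)c1 | intermediate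

10 | pentadeca-O-benzyl 8-bromo-epigallocatechin-3-O-gallate-(4β→8)-catechin-3-O-gallate | O=C(O[C@@H]1[C@@H](c2c(OCc5ccccc5)cc(OCc5ccccc5)c3c2O[C@H](c2ccc(OCc5ccccc5)c(OCc5ccccc5)c2)[C@@H](OC(=O)c2cc(OCc5ccccc5)c(OCc5ccccc5)c(OCc5ccccc5)c2)C3)c2c(OCc5ccccc5)cc(OCc5ccccc5)c(Br)c2O[C@@H]1c1cc(OCc5ccccc5)c(OCc5ccccc5)c(OCc5ccccc5)c1)c1cc(OCc5ccccc5)c(OCc5ccccc5)c(OCc5ccccc5)c1 | intermediate

11 | (E)-1,2-bis(4,4,5,5-tetramethyl-1,3,2-dioxaborolan-2-yl)ethene | CC1(C)OB(/C=C/B2OC(C)(C)C(C)(C)O2)OC1(C)C | starting material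

12 | dimer as 10 with an (E)-2-(pinacolboryl)vinyl group in place of bromine at C8 of the epigallocatechin unit | O=C(O[C@@H]1[C@@H](c2c(OCc5ccccc5)cc(OCc5ccccc5)c3c2O[C@H](c2ccc(OCc5ccccc5)c(OCc5ccccc5)c2)[C@@H](OC(=O)c2cc(OCc5ccccc5)c(OCc5ccccc5)c(OCc5ccccc5)c2)C3)c2c(OCc5ccccc5)cc(OCc5ccccc5)c(/C=C/B6OC(C)(C)C(C)(C)O6)c2O[C@@H]1c1cc(OCc5ccccc5)c(OCc5ccccc5)c(OCc5ccccc5)c1)c1cc(OCc5ccccc5)c(OCc5ccccc5)c(OCc5ccccc5)c1 | intermediate

13 | dimer as 10 with an (E)-2-[3,4,5-tris(benzyloxy)benzoyloxy]vinyl group in place of bromine at C8 of the epigallocatechin unit | O=C(O[C@@H]1[C@@H](c2c(OCc5ccccc5)cc(OCc5ccccc5)c3c2O[C@H](c2ccc(OCc5ccccc5)c(OCc5ccccc5)c2)[C@@H](OC(=O)c2cc(OCc5ccccc5)c(OCc5ccccc5)c(OCc5ccccc5)c2)C3)c2c(OCc5ccccc5)cc(OCc5ccccc5)c(/C=C/OC(=O)c6cc(OCc5ccccc5)c(OCc5ccccc5)c(OCc5ccccc5)c6)c2O[C@@H]1c1cc(OCc5ccccc5)c(OCc5ccccc5)c(OCc5ccccc5)c1)c1cc(OCc5ccccc5)c(OCc5ccccc5)c(OCc5ccccc5)c1 | intermediate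

14 | 3,4-bis(benzyloxy)benzaldehyde | O=Cc1ccc(OCc2ccccc2)c(OCc2ccccc2)c1 | starting material

15 | 3,4-bis(benzyloxy)benzaldehyde dimethyl acetal | COC(OC)c1ccc(OCc2ccccc2)c(OCc2ccccc2)c1 | intermediate

16 | 3,5-bis(benzyloxy)phenol | Oc1cc(OCc2ccccc2)cc(OCc2ccccc2)c1 | starting material

17 | racemic α-chloro-3,4-bis(benzyloxy)benzyl methyl ether | COC(Cl)c1ccc(OCc2ccccc2)c(OCc2ccccc2)c1 | intermediate

18 | racemic [3,5-bis(benzyloxy)phenoxy](methoxy)[3,4-bis(benzyloxy)phenyl]methane | COC(Oc1cc(OCc2ccccc2)cc(OCc2ccccc2)c1)c1ccc(OCc2ccccc2)c(OCc2ccccc2)c1 | intermediate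

19 | docosa-O-benzyl epicatechin-3-O-gallate-(4β→8)-epigallocatechin-3-O-gallate-(4β→8)-catechin-3-O-gallate | O=C(O[C@@H]1[C@@H](c2c(OCc5ccccc5)cc(OCc5ccccc5)c3c2O[C@H](c2ccc(OCc5ccccc5)c(OCc5ccccc5)c2)[C@@H](OC(=O)c2cc(OCc5ccccc5)c(OCc5ccccc5)c(OCc5ccccc5)c2)C3)c2c(OCc5ccccc5)cc(OCc5ccccc5)c([C@H]3c4c(OCc5ccccc5)cc(OCc5ccccc5)cc4O[C@H](c4ccc(OCc5ccccc5)c(OCc5ccccc5)c4)[C@@H]3OC(=O)c3cc(OCc5ccccc5)c(OCc5ccccc5)c(OCc5ccccc5)c3)c2O[C@@H]1c1cc(OCc5ccccc5)c(OCc5ccccc5)c(OCc5ccccc5)c1)c1cc(OCc5ccccc5)c(OCc5ccccc5)c(OCc5ccccc5)c1 | intermediate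

20 | epicatechin-3-O-gallate-(4β→8)-epigallocatechin-3-O-gallate-(4β→8)-catechin-3-O-gallate (CNP0321910.1) | O=C(O[C@@H]1[C@@H](c2c(O)cc(O)c3c2O[C@H](c2ccc(O)c(O)c2)[C@@H](OC(=O)c2cc(O)c(O)c(O)c2)C3)c2c(O)cc(O)c([C@H]3c4c(O)cc(O)cc4O[C@H](c4ccc(O)c(O)c4)[C@@H]3OC(=O)c3cc(O)c(O)c(O)c3)c2O[C@@H]1c1cc(O)c(O)c(O)c1)c1cc(O)c(O)c(O)c1 | target

**Step count and risks**

Total step count: 13. Longest linear sequence: 9 steps (steps 3, 4, 5, 6, 7, 8, 9, 12, 13, from 5 to 20).

Steps most likely to fail: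

1. Step 12 (proposed new method). What may go wrong: insufficient facial or endo/exo selectivity in the annulation; competing Friedel–Crafts attack of the oxocarbenium ion on the free C6 positions of the dimer or on a second molecule of 18; ionisation of 18 with loss of the aryloxy group instead of methoxide; acid-induced scrambling of the interflavan bond. Fallback by known chemistry, setting out from 10 and returning at 19: radical debromination of 10 (Bu3SnH, AIBN, toluene, 90 °C) would give pentadeca-O-benzyl epigallocatechin-3-O-gallate-(4β→8)-catechin-3-O-gallate F1. Commercial (−)-epicatechin would be benzylated on its four phenols (BnBr, K2CO3, DMF) to 5,7,3',4'-tetra-O-benzyl-(−)-epicatechin F2, oxidised at C4 (DDQ, 2-ethoxyethanol, CH2Cl2) to 4β-(2-ethoxyethoxy)-tetra-O-benzyl-epicatechin F3 and esterified with acid 3 (DCC, DMAP, CH2Cl2) to 4β-(2-ethoxyethoxy)-hepta-O-benzyl-epicatechin 3-O-gallate F4. TMSOTf-mediated coupling of F4 with excess F1 (CH2Cl2, −78 → −40 °C) should form the C4–C8 bond anti to the C3 gallate and give 19.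

2. Step 8. What may go wrong: a second coupling of the product boronate with 10, protodeboronation of the electron-rich styrylboronate, or slow oxidative addition with reductive loss of bromine. Fallback, setting out from 10 and returning at 12: Stille coupling with tributyl(vinyl)stannane (Pd(PPh3)4, toluene, 100 °C) would give the 8-vinyl dimer F5, and cross-metathesis with vinylboronic acid pinacol ester (second-generation Grubbs catalyst, CH2Cl2, 40 °C) should deliver 12 as the (E)-isomer.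

3. Step 9. What may go wrong: sluggish transmetalation of the pinacol boronate to copper, with protodeboronation or oxidative homocoupling taking over. Fallback, setting out from 12 and returning at 13: oxidation of the carbon–boron bond (NaBO3·4H2O, THF/H2O, rt) would give the arylacetaldehyde F6. Acid 3 would be converted with oxalyl chloride (cat. DMF, CH2Cl2) into 3,4,5-tris(benzyloxy)benzoyl chloride F7. O-acylation of the enol form of F6 with F7 (Et3N, DMAP, CH2Cl2, 0 °C) should give 13; the (E)-isomer is expected to prevail for steric reasons and any (Z)-isomer would be removed by chromatography.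

**Further compounds**

F1 | step 12 | pentadeca-O-benzyl epigallocatechin-3-O-gallate-(4β→8)-catechin-3-O-gallate (C8–H) | O=C(O[C@@H]1[C@@H](c2c(OCc5ccccc5)cc(OCc5ccccc5)c3c2O[C@H](c2ccc(OCc5ccccc5)c(OCc5ccccc5)c2)[C@@H](OC(=O)c2cc(OCc5ccccc5)c(OCc5ccccc5)c(OCc5ccccc5)c2)C3)c2c(OCc5ccccc5)cc(OCc5ccccc5)cc2O[C@@H]1c1cc(OCc5ccccc5)c(OCc5ccccc5)c(OCc5ccccc5)c1)c1cc(OCc5ccccc5)c(OCc5ccccc5)c(OCc5ccccc5)c1

F2 | step 12 | 5,7,3',4'-tetra-O-benzyl-(−)-epicatechin | O[C@@H]1Cc2c(OCc5ccccc5)cc(OCc5ccccc5)cc2O[C@@H]1c1ccc(OCc5ccccc5)c(OCc5ccccc5)c1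

F3 | step 12 | 4β-(2-ethoxyethoxy)-5,7,3',4'-tetra-O-benzyl-epicatechin | O[C@@H]1[C@@H](OCCOCC)c2c(OCc5ccccc5)cc(OCc5ccccc5)cc2O[C@@H]1c1ccc(OCc5ccccc5)c(OCc5ccccc5)c1

F4 | step 12 | 4β-(2-ethoxyethoxy)-hepta-O-benzyl-epicatechin 3-O-gallate | O=C(O[C@@H]1[C@@H](OCCOCC)c2c(OCc5ccccc5)cc(OCc5ccccc5)cc2O[C@@H]1c1ccc(OCc5ccccc5)c(OCc5ccccc5)c1)c1cc(OCc5ccccc5)c(OCc5ccccc5)c(OCc5ccccc5)c1

F5 | step 8 | dimer as 10 with a vinyl group in place of bromine | O=C(O[C@@H]1[C@@H](c2c(OCc5ccccc5)cc(OCc5ccccc5)c3c2O[C@H](c2ccc(OCc5ccccc5)c(OCc5ccccc5)c2)[C@@H](OC(=O)c2cc(OCc5ccccc5)c(OCc5ccccc5)c(OCc5ccccc5)c2)C3)c2c(OCc5ccccc5)cc(OCc5ccccc5)c(C=C)c2O[C@@H]1c1cc(OCc5ccccc5)c(OCc5ccccc5)c(OCc5ccccc5)c1)c1cc(OCc5ccccc5)c(OCc5ccccc5)c(OCc5ccccc5)c1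

F6 | step 9 | dimer as 10 with a 2-oxoethyl group in place of bromine | O=C(O[C@@H]1[C@@H](c2c(OCc5ccccc5)cc(OCc5ccccc5)c3c2O[C@H](c2ccc(OCc5ccccc5)c(OCc5ccccc5)c2)[C@@H](OC(=O)c2cc(OCc5ccccc5)c(OCc5ccccc5)c(OCc5ccccc5)c2)C3)c2c(OCc5ccccc5)cc(OCc5ccccc5)c(CC=O)c2O[C@@H]1c1cc(OCc5ccccc5)c(OCc5ccccc5)c(OCc5ccccc5)c1)c1cc(OCc5ccccc5)c(OCc5ccccc5)c(OCc5ccccc5)c1

F7 | step 9 | 3,4,5-tris(benzyloxy)benzoyl chloride | O=C(Cl)c1cc(OCc2ccccc2)c(OCc2ccccc2)c(OCc2ccccc2)c1
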